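The earlier runs and the new flask are simulated on assumed constants, and the scatter is random.

The easy mistake with this flask is to reckon how much target has been made; that number climbs and then sags, so I reckon what is left instead.

| setting | noon | dawn | south-east | east |
|---|---|---|---|---|
| substrate | 0.32 M | 0.32 M | 0.32 M | 0.32 M |
| partner | 0.416 M | 0.416 M | 0.416 M | 0.416 M |
| catalyst | 3.2 mM | 13 mM | 6.4 mM | 6.4 mM |
| temperature | 69 °C | 77 °C | 65 °C | 80 °C |
| remark | run made earlier | run made earlier |  |  |
| time |  |  | 5.0 d | 5.0 d |

- noon (time / d: target / %, substrate / %): 0.250: 4, 91; 0.833: 13, 73; 1.25: 12, 69; 2.00: 18, 57; 3.00: 16, 40; 4.00: 15, 34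
- dawn (time / h: target / %, substrate / %): 3.00: 8, 82; 12.0: 23, 56; 15.0: 23, 57; 25.0: 20, 47; 40.0: 16, 36; 48.0: 11, 37

(each reading ± 2 percentage points)

1. the best flask by amount of target, in percent of the substrate charged; "all alike" if 1.5 percentage points covers them all (south-east / east / all alike)
2. amount of target at the end, in percent of the substrate charged, south-east
3. amount of target at the end, in percent of the substrate charged, east

I split the end of a flask into two fractions of the substrate charge. The pool is substrate plus target, which the dormant form drains. The hold is target over substrate, divided by partner left in equivalents of substrate, a reaction quotient. Here I take partner left as charge minus target. The last noon reading gives a hold of 0.384. The dawn reading at 15.0 h gives 0.377, about the same, with 4.06 times the catalyst.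

The pool left gives first-order rates of 0.178 d⁻¹ at noon and 0.367 d⁻¹ at dawn. Both new flasks lie outside the temperatures of these runs, so I extrapolate the logarithm on temperature and get 0.124 d⁻¹ for south-east and 0.481 d⁻¹ for east.

Which number must be good? With the target-to-substrate ratio at its noon value of 0.441, swapping in the dawn ratio of 0.404 moves south-east by 1 percentage point. Keeping the noon rate instead of correcting for temperature moves it by 3.9 points. So in this estimate for south-east, the pool rate moves the number more than the ratio does.

The pool left is 53.7% in south-east and 9.03% in east. My targets are 16.4% and 2.76%.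

The forecast names south-east, with 17% there and 4% in east, where “partner is largely decomposed”.

The flasks give 22.1% in south-east and 2.82% in east, so south-east is best.

    substrate + partner + catalyst ⇌ target + catalyst, rate k1*[substrate]*[partner]*[catalyst] forward; the back reaction follows from the equilibrium constant (K = 1.30 M⁻¹, k = 0.00290 M⁻² s⁻¹, Ea = 60.0 kJ mol⁻¹, ΔH = −17.0 kJ mol⁻¹)
    partner → decomposed reagent (k = 4.10 × 10⁻⁶ s⁻¹, Ea = 124 kJ mol⁻¹)
    substrate ⇌ dormant form (K = 4.80, k = 1.00 × 10⁻⁵ s⁻¹, Ea = 127 kJ mol⁻¹, ΔH = −59.0 kJ mol⁻¹)
    (constants at 80 °C)

South-east ends with substrate at 41.6% and partner at 62.9% of its own charge, or 0.818 equivalents, where charge minus target says 1.08. Its hold on these amounts is 0.651, above my 0.384. The neighbour charged with 1.0 M of partner ends with substrate at 31.3% and partner at 66.0% of its own charge. That hold times these two amounts gives 42.1%, and the neighbour holds 41.1% of target.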